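The flask held 0.20 M of starting material, the limiting reagent against 1.80 equiv of second substrate, and its loading of 0.01 mol% made c(enzyme) 2.00 × 10⁻⁵ M. The grey run had held 1.00 × 10⁻⁵ M.

the same everywhere: enzyme 0.01 mol%

| charge | starting material | second substrate | remark |
|---|---|---|---|
| grey | 0.10 M | 1.8 equiv | run made earlier |
| flask | 0.20 M | 1.80 equiv |  |

- grey (time / min: target / %): 0.200: 4.3; 0.417: 10.0; 0.667: 16.2; 1.33: 31.8; 2.50: 57.7

(scatter of a reading: 1 percentage point)

- apparent order in second substrate when 50% of the starting material are converted (percent change of the rate of making target for one percent more second substrate charged)
- apparent order in enzyme when 50% of the starting material are converted (percent change of the rate of making target for one percent more enzyme charged)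

The bench rule for a line this straight says that each enzyme works at a fixed pace, so the rate is that pace times c(enzyme). The last grey reading gave 2310 min⁻¹ on average since the start, and I carried this number forward as the turnover rate, the target made per minute by each enzyme charged. In the grey run the second substrate had fallen by a third at that reading, yet the slope of the last stretch over the slope up to 1.33 min read 0.926. With a scatter of 1 percentage point on each reading that is no clear fall, so I put the order in second substrate close to zero.

But the flask had twice the c(enzyme) of the grey run, and the line was drawn at a single c(enzyme), so an order of one in enzyme was my assumption. Holding to it, I expected 0.0462 M min⁻¹ in the flask at 50% conversion.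

The forecast gave 0.08 in second substrate and 1 in enzyme, saying of the enzyme part “that is an assumption”.

The flask gave 0.032 in second substrate and 0.69 in enzyme, with a rate of 0.0405 M min⁻¹ at 50% conversion, which is less than my 0.0462 M min⁻¹.

    starting material + enzyme ⇌ starting complex (K = 120 M⁻¹, k = 3300 M⁻¹ s⁻¹)
    second substrate + starting complex ⇌ ternary complex (K = 110 M⁻¹, k = 8200 M⁻¹ s⁻¹)
    ternary complex → enzyme + target (k = 80.0 s⁻¹)
    2 ternary complex ⇌ resting dimer, settled at all times (K = 62000 M⁻¹)

The turnover rate in the flask at that conversion was 2030 min⁻¹, below the average of 2310 min⁻¹ read from the grey run. The order in enzyme stood below one because pairs of ternary complex bind into the resting dimer, which in the flask held 43.9% of the catalyst, each dimer counted as two, after 2.50 min. The same flask without that binding had an order of 1.0 and a rate 1.79 times the actual one, which puts its turnover rate at 3634 min⁻¹.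

All runs were generated by integration with constants of no real substance.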